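**Plan**

1. Cuts, in order: (a) the two aryl–carbon bonds of the lactone ring, C1–C7a and C3–C3a, which leads back to 3,5-dimethoxybenzyne and the α-lithiated N,N-diisopropylcarbamate of the complete side-chain alcohol; (b) the spiroketal at C5''–O1'', C5''–O6'', C3''–C4'' and C8''–C9'', which leads back to acetone N,N-dimethylhydrazone and two terminal epoxides.
2. Enabling feature: C3–O2–C1(=O) of the lactone ring is an O-alkyl carbamate in disguise (carbanion site at C3, acyl donor at C1), and the methoxy group on C7, next to C7a of the benzene ring, is the substituent that steers a nucleophile to the far carbon of a 3-methoxyaryne.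
3. Forward order: the chain first (carbamate of non-8-en-1-ol, epoxide, resolution), then both tetrahydrofuran rings of the spiroketal at once from the bis-alkylated hydrazone, then the lactone ring, closed onto the purchased benzene ring as the two fragments are joined, and last the sorting of the spiro centre.
4. Stereochemistry: C7'' comes from (R)-propylene oxide, C2'' from hydrolytic kinetic resolution, C3 from (−)-sparteine-mediated deprotonation with retentive C–C bond formation; C5'' is an acetal centre without inherent bias and is fixed in the last step by acid equilibration, separation of the two spiro epimers and recycling of the unwanted one.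
5. Helpers: the N,N-diisopropylcarbamoyl group (directs the lithiation, supplies C1, leaves as diisopropylamine) and the bromine and iodine atoms of the aryne precursor (leave as lithium halides).

Key step: step 6

Remark on the chemistry: the spiro carbon of a 2,7-dialkyl-1,6-dioxaspiro[4.4]nonane epimerises whenever acid is present, so the spiroketal carbamate and everything derived from it up to the lactone are carried as the pair of spiro epimers (their SMILES leave this one centre open), and the centre is defined only in the final compound.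

**Route**

Step 1
Reactants: 1 non-8-en-1-ol; 2 N,N-diisopropylcarbamoyl chloride
Product: 3 non-8-en-1-yl N,N-diisopropylcarbamate
Conditions: NaH, THF, 0 °C; then 2, reflux
Reagents that add atoms: none
Why: O-carbamoylation of the sodium alkoxide (nucleophilic acyl substitution) installs the group that later directs the α-lithiation and delivers the lactone carbonyl, and the terminal alkene is inert.

Step 2
Reactants: 3 non-8-en-1-yl N,N-diisopropylcarbamate
Product: 4 rac-7-(oxiran-2-yl)heptyl N,N-diisopropylcarbamate
Conditions: mCPBA, CH2Cl2, 0 °C → rt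
Reagents that add atoms: mCPBA (3-chloroperoxybenzoic acid), OOC(=O)c1cccc(Cl)c1
Why: Prilezhaev epoxidation of the only alkene is chemoselective because the carbamate offers no oxidisable site, and no stereocontrol is sought at this stage.

Step 3
Reactants: 4 rac-7-(oxiran-2-yl)heptyl N,N-diisopropylcarbamate
Product: 5 7-[(2R)-oxiran-2-yl]heptyl N,N-diisopropylcarbamate
Conditions: (R,R)-Co(salen)(OAc) (trivalent cobalt; salen = N,N'-bis(3,5-di-tert-butylsalicylidene)-1,2-cyclohexanediaminate) cat., H2O (0.55 equiv), THF, 0 °C → rt; chromatography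
Reagents that add atoms: none
Why: Hydrolytic kinetic resolution of a terminal epoxide, in which this catalyst enantiomer should hydrolyse the (S)-epoxide and leave the (R)-epoxide (at most half of the material by design) that becomes C2'' of the spiroketal.

Step 4
Reactants: 6 acetone N,N-dimethylhydrazone; 7 (R)-propylene oxide; 5 7-[(2R)-oxiran-2-yl]heptyl N,N-diisopropylcarbamate
Product: 11 7-[(2R,7R)-7-methyl-1,6-dioxaspiro[4.4]nonan-2-yl]heptyl N,N-diisopropylcarbamate (both C5 epimers), via hydroxy hydrazone 8 (not isolated), via dihydroxy hydrazone 9 (not isolated), via keto diol 10 (not isolated)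
Conditions: 6 (1.3 equiv), nBuLi, THF, −78 → 0 °C; 7, −78 °C → rt; nBuLi, −78 → 0 °C; 5 (1.0 equiv), −78 °C → rt; then 2 M HCl, THF/H2O, rt
Reagents that add atoms: none
Why: Regioselective α,α'-bis-alkylation of a ketone N,N-dimethylhydrazone azaenolate by SN2 opening of each epoxide at its terminal carbon carries both carbinol centres over unchanged from 7 and 5, and acid hydrolysis of the hydrazone lets γ,γ'-dihydroxy ketone 10 close both rings by spontaneous double cycloketalisation, with the spiro centre formed without control.

Step 5
Reactants: 12 1-bromo-3,5-dimethoxybenzene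
Product: 13 1-bromo-2-iodo-3,5-dimethoxybenzene
Conditions: N-iodosuccinimide, MeCN, rt, dark
Reagents that add atoms: N-iodosuccinimide, O=C1CCC(=O)N1I
Why: Electrophilic aromatic iodination of a resorcinol dimethyl ether should go to the position ortho to one and para to the other methoxy group (C2, next to bromine) and not to the doubly ortho C4.

Step 6
Reactants: 11 7-[(2R,7R)-7-methyl-1,6-dioxaspiro[4.4]nonan-2-yl]heptyl N,N-diisopropylcarbamate (both C5 epimers); 13 1-bromo-2-iodo-3,5-dimethoxybenzene
Product: 19 (3R)-5,7-dimethoxy-3-{6-[(2R,7R)-7-methyl-1,6-dioxaspiro[4.4]nonan-2-yl]hexyl}-2-benzofuran-1(3H)-one (both C5'' epimers), via lithiated carbamate 14 (not isolated), via aryllithium 15 (not isolated), via aryne 16 (not isolated), via aryllithium adduct 17 (not isolated), via hydroxy amide 18 (not isolated)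
Conditions: 11 (1.3 equiv), sBuLi (1.25 equiv), (−)-sparteine, Et2O, −78 °C, 5 h; separately 13 (1.0 equiv), tBuLi (2.0 equiv), THF/Et2O/pentane 4:1:1, −110 °C; this solution added by cold cannula to 14, −78 → −50 °C; AcOH; aqueous H3PO4 wash (sparteine and excess 11 recovered); crude 18, TsOH·H2O (1.5 equiv), PhMe, 90 °C; chromatography
Reagents that add atoms: none
Why: Proposed new method: the α-oxyalkyllithium 14 should add across the strained in-plane π bond of aryne 16 (carbolithiation, forming C3–C3a), and the aryllithium 17 that results is held next to the carbamate carbonyl and should attack it in an anionic homo-Fries 1,4 O→C carbamoyl shift (forming C1–C7a) to leave the alkoxide of 18, which the acid then lactonises with loss of diisopropylamine. The closest known reaction types are the addition of alkyllithiums and stabilised carbanions to arynes with capture of the new aryl anion by a carbonyl group of the nucleophile (aryne acyl-alkylation), the anionic homo-Fries rearrangement of ortho-lithiated benzyl carbamates that is used to make phthalides, and the retentive substitution of sparteine-complexed lithiated O-alkyl carbamates by electrophiles; what is new is the aryne as the electrophile for such a carbanion. The lactone ring (C1, O2, C3, C3a, C7a) is closed twice on the same carbonyl carbon, both times 5-exo-trig: first by C7a–Li on the carbamate C=O, which opens again to the amide, then by the C3 hydroxyl on the protonated amide. C3 is set by reagent control, since sBuLi/(−)-sparteine removes the pro-S hydrogen to give the (S)-lithium compound, which is configurationally stable at −78 °C, and a non-benzylic α-oxyalkyllithium is substituted with retention, which gives (3R); the remote centres of the side chain have no say. The step needs regioselective attack on the unsymmetrical aryne, which the methoxy group next to the triple bond secures by distorting and polarising it so that carbon attacks the far aryne carbon and the negative charge develops next to oxygen, and it needs the carbanion to survive aryne generation, which is secured by releasing the aryne from the separately made reservoir 15 (loss of LiBr at −78 °C without base, amine or fluoride) and by keeping 14 in excess so that the product alkoxide is not arylated. C5'' equilibrates in the acid stage, so 19 is expected as the pair of C5'' epimers, which the last step sorts.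

Step 7
Reactants: 19 (3R)-5,7-dimethoxy-3-{6-[(2R,7R)-7-methyl-1,6-dioxaspiro[4.4]nonan-2-yl]hexyl}-2-benzofuran-1(3H)-one (both C5'' epimers)
Product: 20 (3R)-5,7-dimethoxy-3-{6-[(2R,5S,7R)-7-methyl-1,6-dioxaspiro[4.4]nonan-2-yl]hexyl}-2-benzofuran-1(3H)-one
Conditions: preparative HPLC (silica, hexane/EtOAc) to collect 20; the (5''R) epimer fraction: CSA (cat.), CH2Cl2, rt, back to the pair, then HPLC again; cycle repeated
Reagents that add atoms: none
Why: Acid-catalysed spiroketal epimerisation through the ring-opened oxocarbenium ion interconverts the two C5'' epimers while C2'', C7'' and C3 stay untouched (C3 cannot ionise, being meta to both methoxy groups and next to the acyl-bearing carbon), and since no thermodynamic bias between the epimers is expected, the (5''S) configuration is secured by separating the pair and recycling the unwanted epimer, not by selectivity.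

**Compound list**

1 | non-8-en-1-ol | C=CCCCCCCCO | starting material
2 | N,N-diisopropylcarbamoyl chloride | CC(C)N(C(C)C)C(=O)Cl | starting material
3 | non-8-en-1-yl N,N-diisopropylcarbamate | C=CCCCCCCCOC(=O)N(C(C)C)C(C)C | intermediate
4 | rac-7-(oxiran-2-yl)heptyl N,N-diisopropylcarbamate | CC(C)N(C(C)C)C(=O)OCCCCCCCC1CO1 | intermediate
5 | 7-[(2R)-oxiran-2-yl]heptyl N,N-diisopropylcarbamate | CC(C)N(C(C)C)C(=O)OCCCCCCC[C@@H]1CO1 | intermediate
6 | acetone N,N-dimethylhydrazone | CC(C)=NN(C)C | starting material
7 | (R)-propylene oxide, (2R)-2-methyloxirane | C[C@@H]1CO1 | starting material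
8 | (5R)-5-hydroxyhexan-2-one N,N-dimethylhydrazone (lithium alkoxide in the flask, not isolated) | C[C@@H](O)CCC(C)=NN(C)C | intermediate
9 | (8R,14R)-11-(2,2-dimethylhydrazinylidene)-8,14-dihydroxypentadecyl N,N-diisopropylcarbamate (not isolated) | C[C@@H](O)CCC(CC[C@H](O)CCCCCCCOC(=O)N(C(C)C)C(C)C)=NN(C)C | intermediate
10 | (8R,14R)-8,14-dihydroxy-11-oxopentadecyl N,N-diisopropylcarbamate (not isolated) | C[C@@H](O)CCC(=O)CC[C@H](O)CCCCCCCOC(=O)N(C(C)C)C(C)C | intermediate
11 | 7-[(2R,7R)-7-methyl-1,6-dioxaspiro[4.4]nonan-2-yl]heptyl N,N-diisopropylcarbamate, both C5 epimers (spiro centre left open) | CC(C)N(C(C)C)C(=O)OCCCCCCC[C@@H]1CCC2(CC[C@@H](C)O2)O1 | intermediate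
12 | 1-bromo-3,5-dimethoxybenzene | COc1cc(OC)cc(Br)c1 | starting material
13 | 1-bromo-2-iodo-3,5-dimethoxybenzene | COc1cc(OC)c(I)c(Br)c1 | intermediate
14 | (1S)-1-lithio-7-[(2R,7R)-7-methyl-1,6-dioxaspiro[4.4]nonan-2-yl]heptyl N,N-diisopropylcarbamate, (−)-sparteine complex (not isolated; spiro centre left open) | [Li][C@@H](CCCCCC[C@@H]1CCC2(CC[C@@H](C)O2)O1)OC(=O)N(C(C)C)C(C)C | intermediate
15 | 2-bromo-4,6-dimethoxyphenyllithium (not isolated) | COc1cc(OC)c([Li])c(Br)c1 | intermediate
16 | 3,5-dimethoxybenzyne, 1,2-didehydro-3,5-dimethoxybenzene (not isolated) | COC1=CC(OC)=CC#C1 | intermediate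
17 | (1R)-1-(2-lithio-3,5-dimethoxyphenyl)-7-[(2R,7R)-7-methyl-1,6-dioxaspiro[4.4]nonan-2-yl]heptyl N,N-diisopropylcarbamate (not isolated; spiro centre left open) | COc1cc(OC)c([Li])c(c1)[C@@H](CCCCCC[C@@H]1CCC2(CC[C@@H](C)O2)O1)OC(=O)N(C(C)C)C(C)C | intermediate
18 | 2-{(1R)-1-hydroxy-7-[(2R,7R)-7-methyl-1,6-dioxaspiro[4.4]nonan-2-yl]heptyl}-4,6-dimethoxy-N,N-diisopropylbenzamide (crude, not purified; spiro centre left open) | COc1cc(OC)c(C(=O)N(C(C)C)C(C)C)c(c1)[C@@H](CCCCCC[C@@H]1CCC2(CC[C@@H](C)O2)O1)O | intermediate
19 | (3R)-5,7-dimethoxy-3-{6-[(2R,7R)-7-methyl-1,6-dioxaspiro[4.4]nonan-2-yl]hexyl}-2-benzofuran-1(3H)-one, both C5'' epimers (spiro centre left open) | COc1cc(OC)c2c(c1)[C@@H](CCCCCC[C@@H]1CCC3(CC[C@@H](C)O3)O1)OC2=O | intermediate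
20 | (3R)-5,7-dimethoxy-3-{6-[(2R,5S,7R)-7-methyl-1,6-dioxaspiro[4.4]nonan-2-yl]hexyl}-2-benzofuran-1(3H)-one | COc1cc(OC)c2c(c1)[C@@H](CCCCCC[C@@H]1CC[C@]3(CC[C@@H](C)O3)O1)OC2=O | target

**Step count**

Total steps: 7. Longest linear sequence: 6 (steps 1, 2, 3, 4, 6, 7); step 5 is a one-step branch.

**Steps most likely to fail**

Step 6 (Proposed new method). What may go wrong: consumption of the carbanion by halogen–lithium exchange or protonation in place of carbolithiation, self-addition of the aryllithium reservoir to the aryne, erosion of configuration if the mixture has to be warmed before the aryne is released, and arylation of the product alkoxide. The fallback uses known chemistry, sets out from 11 and comes back at 19. Carbamate 11 is lithiated as before (sBuLi, (−)-sparteine, Et2O, −78 °C) and trapped with 3,5-dimethoxyphenylboronic acid pinacol ester. Lithiation–borylation (ate complex with retention, 1,2-aryl shift with inversion on warming, MgBr2·OEt2 if needed) should give the (R)-benzylic pinacol boronic ester F1. Oxidation with H2O2/NaOH proceeds with retention and should give the (R)-benzylic alcohol F2, which carries the C3 configuration of the target. NaH and N,N-diethylcarbamoyl chloride convert it into the N,N-diethylcarbamate F3. NBS in MeCN at 0 °C brominates ortho to the side chain and para to a methoxy group to give the aryl bromide F4. tBuLi (2 equiv, THF, −78 °C) effects bromine–lithium exchange and the anionic homo-Fries shift to give the N,N-diethyl hydroxy amide F5. TsOH in toluene lactonises F5 to 19, the same epimer pair, which then enters step 7.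

Step 4. What may go wrong: loss of regiocontrol in the second deprotonation (α in place of α'), or stalling of the second epoxide opening in the aggregated alkoxide–azaenolate. The fallback replaces the ketone enolate equivalent by an alkyne as the masked ketone, sets out from 5 and comes back at 11. Epoxide 5 is opened at its terminal carbon by 3-lithio-1-(trimethylsilyl)propyne (from 1-(trimethylsilyl)propyne, nBuLi, THF, −78 °C; BF3·OEt2) to give the silyl alkynol F6. K2CO3 in MeOH removes the silyl group to give the terminal alkynol F7. Its dilithium alkoxide–acetylide (nBuLi, 2.2 equiv, THF/DMPU) opens (R)-propylene oxide 7 to give the alkyne diol F8. AuCl (cat., MeOH, rt) effects double hydroalkoxylation, in which the C8 hydroxyl closes 5-exo-dig and the C14 hydroxyl adds to the same alkyne carbon, and should give 11 as the same epimer pair.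

Step 7. What may go wrong: incomplete chromatographic resolution of the two spiro epimers on the fully assembled phthalide, and loss of material over repeated acid and separation cycles, since the equilibrium offers no bias. The fallback sorts the spiro centre on the robust carbamate and applies no acid afterwards; it sets out from 11 and comes back at 20. The pair 11 is separated by preparative chromatography, the unwanted epimer being returned to CSA in CH2Cl2, to give the single-epimer (2R,5S,7R)-spiroketal carbamate F9. Lithiation (sBuLi, (−)-sparteine, Et2O, −78 °C), trapping with 3,5-dimethoxyphenylboronic acid pinacol ester and thermal 1,2-migration in refluxing Et2O without a Lewis acid should give the single-epimer (R)-benzylic pinacol boronic ester F10. NaOH/H2O2 oxidises it with retention to the single-epimer (R)-benzylic alcohol F11. NBS with solid NaHCO3 in MeCN at 0 °C brominates ortho to the side chain to give the single-epimer bromo alcohol F12. Carbonylative lactonisation (PdCl2(PPh3)2 cat., CO 1 atm, K2CO3, DMF, 80 °C) closes the phthalide under basic conditions and should give 20 directly. All chromatography after F9 is run on Et3N-deactivated silica so that the spiro centre is not touched again.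

**Further compounds**

F1 | step 6 | 2-{(1R)-1-(3,5-dimethoxyphenyl)-7-[(2R,7R)-7-methyl-1,6-dioxaspiro[4.4]nonan-2-yl]heptyl}-4,4,5,5-tetramethyl-1,3,2-dioxaborolane | COc1cc(OC)cc(c1)[C@@H](CCCCCC[C@@H]1CCC2(CC[C@@H](C)O2)O1)B1OC(C)(C)C(C)(C)O1
F2 | step 6 | (1R)-1-(3,5-dimethoxyphenyl)-7-[(2R,7R)-7-methyl-1,6-dioxaspiro[4.4]nonan-2-yl]heptan-1-ol | COc1cc(OC)cc(c1)[C@@H](CCCCCC[C@@H]1CCC2(CC[C@@H](C)O2)O1)O
F3 | step 6 | (1R)-1-(3,5-dimethoxyphenyl)-7-[(2R,7R)-7-methyl-1,6-dioxaspiro[4.4]nonan-2-yl]heptyl N,N-diethylcarbamate | COc1cc(OC)cc(c1)[C@@H](CCCCCC[C@@H]1CCC2(CC[C@@H](C)O2)O1)OC(=O)N(CC)CC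
F4 | step 6 | (1R)-1-(2-bromo-3,5-dimethoxyphenyl)-7-[(2R,7R)-7-methyl-1,6-dioxaspiro[4.4]nonan-2-yl]heptyl N,N-diethylcarbamate | COc1cc(OC)c(Br)c(c1)[C@@H](CCCCCC[C@@H]1CCC2(CC[C@@H](C)O2)O1)OC(=O)N(CC)CC
F5 | step 6 | N,N-diethyl-2-{(1R)-1-hydroxy-7-[(2R,7R)-7-methyl-1,6-dioxaspiro[4.4]nonan-2-yl]heptyl}-4,6-dimethoxybenzamide | COc1cc(OC)c(C(=O)N(CC)CC)c(c1)[C@@H](CCCCCC[C@@H]1CCC2(CC[C@@H](C)O2)O1)O
F6 | step 4 | (8R)-8-hydroxy-12-(trimethylsilyl)dodec-11-yn-1-yl N,N-diisopropylcarbamate | C[Si](C)(C)C#CCC[C@H](O)CCCCCCCOC(=O)N(C(C)C)C(C)C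
F7 | step 4 | (8R)-8-hydroxydodec-11-yn-1-yl N,N-diisopropylcarbamate | C#CCC[C@H](O)CCCCCCCOC(=O)N(C(C)C)C(C)C
F8 | step 4 | (8R,14R)-8,14-dihydroxypentadec-11-yn-1-yl N,N-diisopropylcarbamate | C[C@@H](O)CC#CCC[C@H](O)CCCCCCCOC(=O)N(C(C)C)C(C)C
F9 | step 7 | 7-[(2R,5S,7R)-7-methyl-1,6-dioxaspiro[4.4]nonan-2-yl]heptyl N,N-diisopropylcarbamate | CC(C)N(C(C)C)C(=O)OCCCCCCC[C@@H]1CC[C@]2(CC[C@@H](C)O2)O1
F10 | step 7 | 2-{(1R)-1-(3,5-dimethoxyphenyl)-7-[(2R,5S,7R)-7-methyl-1,6-dioxaspiro[4.4]nonan-2-yl]heptyl}-4,4,5,5-tetramethyl-1,3,2-dioxaborolane | COc1cc(OC)cc(c1)[C@@H](CCCCCC[C@@H]1CC[C@]2(CC[C@@H](C)O2)O1)B1OC(C)(C)C(C)(C)O1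
F11 | step 7 | (1R)-1-(3,5-dimethoxyphenyl)-7-[(2R,5S,7R)-7-methyl-1,6-dioxaspiro[4.4]nonan-2-yl]heptan-1-ol | COc1cc(OC)cc(c1)[C@@H](CCCCCC[C@@H]1CC[C@]2(CC[C@@H](C)O2)O1)O
F12 | step 7 | (1R)-1-(2-bromo-3,5-dimethoxyphenyl)-7-[(2R,5S,7R)-7-methyl-1,6-dioxaspiro[4.4]nonan-2-yl]heptan-1-ol | COc1cc(OC)c(Br)c(c1)[C@@H](CCCCCC[C@@H]1CC[C@]2(CC[C@@H](C)O2)O1)O
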